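# Proposed synthesis of CNP0196568.1 (compound 10) through a head-to-head chalcone photodimer with a sacrificial C2–C2'' bond

## Analysis of the target

Target 10 is a 3,3''-biflavanone: two 2-arylchroman-4-one units (rings A, C, B and A'', C'', B''; flavanone numbering, second unit double-primed) are joined by one single bond between C3 and C3''. Both rings A are 5,7-dihydroxylated; ring B is 4-methoxyphenyl and ring B'' is 4-hydroxyphenyl, and this one O-methyl group is all that breaks the C2 symmetry of the skeleton. The four stereocentres C2, C3, C3'' and C2'' are contiguous and have the configuration (2S,3R,2''S,3''R): each ring C is 2,3-trans, and C3/C3'' stand in the like relationship (the unlike one belongs to the meso-type series). Sensitive sites are the benzylic C2–O1 and C2''–O1'' bonds, which open by retro-oxa-Michael reaction or, with a free para oxygen, through a quinone methide; the C3 and C3'' hydrogens α to the ketones; and the oxidisable phloroglucinol-type rings A. The difficulty lies in forming the crowded C3–C3'' bond with like relative and defined absolute configuration, and in telling apart two remote, chemically equivalent ring B oxygens. The strategy rests on the chain C2–C3–C3''–C2'': it carries rings B and B'' at its ends and the two ring A carbonyl groups (C4 and C4'') on its inner carbons. One more bond, between C2 and C2'', would make it a 1,2-diaroyl-3,4-diarylcyclobutane, the head-to-head [2+2] dimer of a 2'-hydroxychalcone. That bond lies between two para-oxygenated benzylic carbons and can be broken again by oxidation, and the ring A phenols ortho to C4 and C4'' are placed to become O1 and O1''.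

## Retrosynthetic reasoning

**10 ⇐ 9.** The last operation removes only the four benzyl ethers on rings A and A''. Benzyl is chosen there so that the final step is a neutral hydrogenolysis. A final acidic or basic deprotection would endanger the C2/C3 pair of each unit, because C2 is labile through ring opening and C3 through enolisation, and inversion of both would turn a unit into its mirror image.

**9 ⇐ 8.** The O–CH3 bond on ring B is cut at the stage where the two ring B phenols are the only free hydroxyls. They are equivalent by symmetry, so the forward methylation is statistical. This is the price of a symmetric dimerisation and is paid late, on a compound that can be recovered and recycled.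

**8 ⇐ 7 ⇐ 6.** The ether bonds O1–C2 and O1''–C2'' are cut to give the bis(quinone methide) 7 with free ring A phenols. Joining C2 to C2'' in 7 then leads back to cyclobutane 6. This turns the real problem of the target, the C3–C3'' bond with like configuration, into the trans-diaroyl configuration of a cyclobutane. C2 and C2'' need no control in 6, because they become planar in 7 and are re-formed trans to C3 and C3'' on ring closure. The forward reaction has to remove two electrons and two protons from the ring B phenols of 6 and break only the strained bis-benzylic C2–C2'' bond, not C3–C3''.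

**6 ⇐ 5.** The ring B oxygens are masked as methoxymethyl ethers during the aldol condensation and the photoreaction. They are unmasked by acid at the cyclobutane stage, where acid cannot change any stereocentre, and this leaves benzyl as the only protecting group for the end.

**5 ⇐ 4 + 4.** Cutting C3–C3'' and C2–C2'' gives two molecules of chalcone 4. This is where the strategy gains most: both bonds, the ring and the C3/C3'' configuration arise in one step from a simple achiral enone. The forward reaction needs head-to-head regiochemistry, trans aroyl groups and one enantiomer. A chiral Lewis acid bound to the 2'-hydroxy ketone, together with a visible-light triplet sensitiser, is to provide them.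

**4 ⇐ 2 + 3.** The Cα=Cβ bond of the enone is cut by a retro-aldol condensation into methyl ketone 2 and aldehyde 3, a reliable and convergent step.

**2 ⇐ 1.** Two of the three hydroxyls of 1 are benzylated. The third, chelated to the carbonyl, stays free and is used twice later, as the binding site for the Lewis acid in the key step and as the nucleophile that becomes O1.

## Alternatives that were turned down

**Alternative 1:** Double Friedel–Crafts closure of rings C.
- Disconnection: the two aryl ketone bonds C4–C4a and C4''–C4a''. The precursor is the open-chain diacid A2, a 2,3-disubstituted succinic acid. Its two benzylic carbons (the later C2 and C2'') each carry a 4-acetoxyphenyl group and a 3,5-bis(benzyloxy)phenyl ether, and all four stereocentres are already in place.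
- Forward key step: activation of both carboxyl groups (bis-acid chloride with a strong Lewis acid at low temperature, or a mixed anhydride) and twofold intramolecular acylation ortho to the ether oxygens, closing both rings C to give A1.
- For it: the closure is regiochemically unambiguous, since both ortho positions of each symmetric, doubly activated aryl ether are equivalent. Chromanone formation by acylation is textbook chemistry. No stereocentre is made in the key step, so stereocontrol moves to well-studied acyclic and lactone chemistry.
- Against it:
  - The benzylic aryl ether bonds of A2 lie para to an acyloxy group and ionise under the Lewis acids needed, with loss of C2 configuration or elimination.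
  - An activated succinic acid tends to close to the five-membered anhydride or to form a ketene, which epimerises C3/C3'' and allows only one acylation.
  - A2 needs two stereoselective aryl ether formations at hindered benzylic carbons on a like-configured succinate, many steps from commercial material.
  - A1 is still symmetric at the ring B oxygens, so the statistical mono-methylation is not avoided.
- Comparison: on precedent for the ring-forming event this alternative is stronger. The chosen route offers a precursor two steps from purchasable compounds, formation of C3–C3'' with its configuration in one catalytic step, and C2–O1 bonds that are made last under thermodynamic control instead of being carried through strongly acidic chemistry.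

**Alternative 2:** Transannular alkyne–alkene [2+2], then cyclobutene cleavage.
- Disconnection: the C3–C4 and C3''–C4'' bonds, after retro-cleavage of a cyclobutene C4=C4'' bond into the two ketones. The precursor is the twelve-membered macrocycle A4. In it a diaryl alkyne (C4≡C4'') links rings A and A'', and an E alkene (C3=C3'') links the stereodefined benzylic ether carbons C2 and C2''.
- Forward key step: triplet-sensitised transannular cycloaddition gives the tetracyclic cyclobutene A3 and closes both pyran rings at once. Oxidative cleavage of C4=C4'' would later reveal the ketones.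
- For it: the two ring B groups differ from the start (methyl and benzyl ether), so no statistical step is needed. This is a clear advantage over the chosen route. The ring enforces the regiochemistry, and C2/C2'' are set before the photoreaction.
- Against it:
  - A4 holds an alkyne, an E alkene and two ortho-phenylene units in twelve ring atoms, so it is strained and needs a long synthesis with two enantioselective benzylic ether centres and a macrocyclisation.
  - Cycloadditions of diaryl alkynes to cyclobutenes are little developed, and the product is itself a stilbene-type chromophore that can react on.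
  - A stepwise triplet addition need not be stereospecific at C3/C3''.
  - The tetrasubstituted double bond must be cleaved oxidatively in the presence of several electron-rich arenes.
- Comparison: both routes use a temporary four-membered ring and an unproven cleavage. The chosen route reaches its photosubstrate in two steps instead of through a macrocycle, and its cleavage is driven by the phenols that the target itself carries.

**Alternative 3:** Double asymmetric conjugate arylation of a 3,3'-bichromone.
- Disconnection: the two aryl–carbon bonds C2–C1' and C2''–C1'''. The precursors are the bichromone A6 and the boronic acids A7 and A8.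
- Forward key step: a chiral palladium catalyst adds A7 and then A8 to the two C2=C3 bonds, giving A5. C2 and C2'' are set by the catalyst; C3 and C3'' arise on protonation and must settle trans.
- For it: asymmetric conjugate arylation of chromones to flavanones is an established reaction type. The same catalyst sense at both C2 centres gives the like series once C3 and C3'' are trans. The two aryl groups come from two different reagents. A5 is the benzyl ether of 9, one hydrogenolysis from 10. On precedent of the reaction type and on differentiation of the rings B this alternative is stronger than the chosen route.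
- Against it:
  - Each C2=C3 bond of A6 carries the other chromone at C3. Such α-substituted, twisted enones lie outside the usual scope of the insertion step, and the 5-alkoxy groups lower the electrophilicity further.
  - The first addition must stop at one of two equivalent chromones.
  - The second addition meets a chiral substrate, with a matched or mismatched outcome.
  - C3/C3'' come from enolate protonation and would need equilibration under conditions that can also open the flavanone.
  - A6 needs a synthesis of its own.
- Comparison: the chosen strategy forms C3–C3'' between two unhindered radical centres and from a simpler precursor. It pays for this with a statistical methylation and two unproven steps.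

Key step: step 3

## Remarks on the chemistry

- For 5 and 6 the four ring carbons are also called C2, C3, C3'' and C2'' (flavanone numbering). In their systematic names these are cyclobutane C4, C1, C2 and C3.
- Aldehyde 3 is taken as a purchasable compound; if it is not at hand, it is one O-alkylation away from the corresponding hydroxy aldehyde.
- Which enantiomer of the PyBox ligand gives 5 and not its mirror image has to be fixed in the first experiment; the (S,S) ligand is written.

## Route

Step 1
Reactants: 1 1-(2,4,6-trihydroxyphenyl)ethan-1-one (2',4',6'-trihydroxyacetophenone, dried)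
Product: 2 1-[2,4-bis(benzyloxy)-6-hydroxyphenyl]ethan-1-one
Conditions: BnBr (2.1 equiv), K2CO3 (2.2 equiv), DMF, 0 °C to rt
Reagents that add atoms: benzyl bromide, BrCc1ccccc1
Why: Williamson ether synthesis: the 4-hydroxyl and one of the two equivalent ortho hydroxyls are alkylated, while the last ortho hydroxyl stays free because its proton is held in the hydrogen bond to the acetyl carbonyl. Limiting the benzyl bromide to two equivalents keeps tri-O- and C-benzylation low.

Step 2
Reactants: 2 1-[2,4-bis(benzyloxy)-6-hydroxyphenyl]ethan-1-one, 3 4-(methoxymethoxy)benzaldehyde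
Product: 4 (E)-1-[2,4-bis(benzyloxy)-6-hydroxyphenyl]-3-[4-(methoxymethoxy)phenyl]prop-2-en-1-one
Conditions: KOH (50% aq.), EtOH–THF, rt; then aq. NH4Cl
Reagents that add atoms: none
Why: Claisen–Schmidt condensation: the ketone enolate adds to the non-enolisable aldehyde and the aldol loses water (E1cB) to the conjugated enone with the more stable E geometry. Benzyl and MOM ethers are stable to hydroxide, and the mild ammonium chloride quench spares the acetal.

Step 3
Reactants: 4 (E)-1-[2,4-bis(benzyloxy)-6-hydroxyphenyl]-3-[4-(methoxymethoxy)phenyl]prop-2-en-1-one (two molecules)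
Product: 5 [(1S,2S,3R,4R)-3,4-bis[4-(methoxymethoxy)phenyl]cyclobutane-1,2-diyl]bis{[2,4-bis(benzyloxy)-6-hydroxyphenyl]methanone}, the all-trans head-to-head dimer
Conditions: Sc(OTf)3 (10 mol%), (S,S)-t-Bu-PyBox (15 mol%), Ru(bpy)3(PF6)2 (2.5 mol%), i-PrOAc–MeCN 3:1, 0.3 M, blue LEDs (450 nm), rt, degassed
Reagents that add atoms: none
Why: Proposed new method: the chiral scandium complex chelates the 2'-hydroxy ketone of 4 and lowers the triplet energy of the bound chalcone, so that only this chalcone is sensitised by excited Ru(bpy)3(PF6)2 through energy transfer, while free 4 stays in the ground state and serves as the partner. The triplet enone bonds through its β-carbon (future C2) to the β-carbon of a second molecule of 4 (future C2''), giving a triplet 1,4-biradical with both spins α to the ketones; after intersystem crossing, radical–radical recombination forms C3–C3'' and closes the four-membered ring, so the ring is made by a stepwise [2+2] with closure through collapse of the biradical. The closest known reaction type is the enantioselective [2+2] of 2'-hydroxychalcones with dienes and styrenes under a chiral Lewis acid and a triplet sensitiser, together with the head-to-head photodimerisation of chalcones; an enone as the alkene partner under chiral control is the new element. C2 and C2'' are set in the first bond: the face of the bound chalcone is chosen by the PyBox–scandium environment, and the partner approaches with its aryl group anti, so the two aryl groups become trans. C3 and C3'' are set in the ring closure, where the freely rotating biradical closes with each aroyl group trans to its neighbouring aryl group and hence trans to the other aroyl group. Head-to-head regiochemistry follows from β–β bonding, which leaves both radicals stabilised by a carbonyl group; the all-trans outcome follows from the lifetime of the biradical; the absolute configuration comes from the one chiral complex, and since 5 is C2-symmetric one controlled face fixes all four centres. Only the trans-diaroyl relationship and its absolute sense are carried into 10, because C2 and C2'' are made planar again in step 5.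

Step 4
Reactants: 5 [(1S,2S,3R,4R)-3,4-bis[4-(methoxymethoxy)phenyl]cyclobutane-1,2-diyl]bis{[2,4-bis(benzyloxy)-6-hydroxyphenyl]methanone}
Product: 6 [(1S,2S,3R,4R)-3,4-bis(4-hydroxyphenyl)cyclobutane-1,2-diyl]bis{[2,4-bis(benzyloxy)-6-hydroxyphenyl]methanone}
Conditions: HCl (conc., 5 equiv), MeOH–THF, 45 °C
Reagents that add atoms: none
Why: Acid-catalysed methanolysis of the two aryl MOM acetals; aryl benzyl ethers and the ketones are inert. No stereocentre can drift: C2 and C2'' are not epimerisable, and with them fixed the all-trans arrangement at C3 and C3'' is the thermodynamic one.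

Step 5
Reactants: 6 [(1S,2S,3R,4R)-3,4-bis(4-hydroxyphenyl)cyclobutane-1,2-diyl]bis{[2,4-bis(benzyloxy)-6-hydroxyphenyl]methanone}
Product: 8 (2S,3R,2''S,3''R)-5,7,5'',7''-tetrakis(benzyloxy)-4',4'''-dihydroxy-3,3''-biflavanone, via bis(quinone methide) 7 (not isolated)
Conditions: graphite anode, Pt cathode, undivided cell, constant current (2.1 F/mol), n-Bu4NPF6 (0.1 M), 2,6-lutidine (3 equiv), CH2Cl2–HFIP 4:1, 0 °C
Reagents that add atoms: none
Why: Proposed new method: lutidine-assisted anodic oxidation takes one electron and one proton from each ring B phenol of 6; the phenoxyl spin density at the para carbons weakens the strained bis-benzylic C2–C2'' bond, which breaks to bis(quinone methide) 7, and each quinone methide is captured by the neighbouring chelated ring A phenol in a 6-exo-trig oxa-1,6-addition that forms O1–C2 and O1''–C2''. C3 and C3'' are not touched, and C2 and C2'' form trans to them because aryl group and C3 substituent are both equatorial in the closing chromanone and the addition is reversible through the quinone methide. The closest known reaction types are the oxidative generation of para-quinone methides from 4-alkylphenols with intramolecular capture by a phenol, and the cleavage of the bis-benzylic bond in oxidised 1,2-diarylcyclobutanes.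

Step 6
Reactants: 8 (2S,3R,2''S,3''R)-5,7,5'',7''-tetrakis(benzyloxy)-4',4'''-dihydroxy-3,3''-biflavanone
Product: 9 (2S,3R,2''S,3''R)-5,7,5'',7''-tetrakis(benzyloxy)-4'''-hydroxy-4'-methoxy-3,3''-biflavanone
Conditions: MeOH (1.0 equiv), PPh3 (1.1 equiv), DIAD (1.1 equiv), THF, 0 °C
Reagents that add atoms: methanol, CO
Why: Mitsunobu etherification of a phenol with methanol, chosen because it needs no added base that could open the 4'-hydroxyflavanone through its phenoxide. The two ring B phenols are the only free hydroxyls and are equivalent, so one equivalent of methanol should give mono-ether 9 as the main component of a statistical mixture with the di-ether and recovered 8, which is recycled.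

Step 7
Reactants: 9 (2S,3R,2''S,3''R)-5,7,5'',7''-tetrakis(benzyloxy)-4'''-hydroxy-4'-methoxy-3,3''-biflavanone
Product: 10 (2S,3R,2''S,3''R)-5,7,5'',7'',4'''-pentahydroxy-4'-methoxy-3,3''-biflavanone (CNP0196568.1)
Conditions: H2 (1 atm), 10% Pd/C, EtOAc–MeOH, rt
Reagents that add atoms: none
Why: Heterogeneous hydrogenolysis of the four aryl benzyl ethers under neutral conditions; the methyl ether, the ketones and the four stereocentres are not affected. The reaction is stopped when debenzylation is complete, since the benzylic C2–O1 and C2''–O1'' bonds are cleaved only much more slowly.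

## Compound list

1 | 1-(2,4,6-trihydroxyphenyl)ethan-1-one | CC(=O)c1c(O)cc(O)cc1O | starting material
2 | 1-[2,4-bis(benzyloxy)-6-hydroxyphenyl]ethan-1-one | CC(=O)c1c(O)cc(OCc2ccccc2)cc1OCc1ccccc1 | intermediate
3 | 4-(methoxymethoxy)benzaldehyde | COCOc1ccc(C=O)cc1 | starting material
4 | (E)-1-[2,4-bis(benzyloxy)-6-hydroxyphenyl]-3-[4-(methoxymethoxy)phenyl]prop-2-en-1-one | COCOc1ccc(/C=C/C(=O)c2c(O)cc(OCc3ccccc3)cc2OCc2ccccc2)cc1 | intermediate
5 | [(1S,2S,3R,4R)-3,4-bis[4-(methoxymethoxy)phenyl]cyclobutane-1,2-diyl]bis{[2,4-bis(benzyloxy)-6-hydroxyphenyl]methanone} | O=C(c1c(O)cc(OCc2ccccc2)cc1OCc1ccccc1)[C@H]1[C@H](c2ccc(OCOC)cc2)[C@@H](c2ccc(OCOC)cc2)[C@@H]1C(=O)c1c(O)cc(OCc2ccccc2)cc1OCc1ccccc1 | intermediate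
6 | [(1S,2S,3R,4R)-3,4-bis(4-hydroxyphenyl)cyclobutane-1,2-diyl]bis{[2,4-bis(benzyloxy)-6-hydroxyphenyl]methanone} | O=C(c1c(O)cc(OCc2ccccc2)cc1OCc1ccccc1)[C@H]1[C@H](c2ccc(O)cc2)[C@@H](c2ccc(O)cc2)[C@@H]1C(=O)c1c(O)cc(OCc2ccccc2)cc1OCc1ccccc1 | intermediate
7 | (2S,3S)-1,4-bis[2,4-bis(benzyloxy)-6-hydroxyphenyl]-2,3-bis[(4-oxocyclohexa-2,5-dien-1-ylidene)methyl]butane-1,4-dione | O=C(c1c(O)cc(OCc2ccccc2)cc1OCc1ccccc1)[C@@H](C=C1C=CC(=O)C=C1)[C@H](C=C1C=CC(=O)C=C1)C(=O)c1c(O)cc(OCc2ccccc2)cc1OCc1ccccc1 | intermediate
8 | (2S,3R,2''S,3''R)-5,7,5'',7''-tetrakis(benzyloxy)-4',4'''-dihydroxy-3,3''-biflavanone | Oc1ccc([C@H]2Oc3cc(OCc4ccccc4)cc(OCc4ccccc4)c3C(=O)[C@@H]2[C@H]2C(=O)c3c(OCc4ccccc4)cc(OCc4ccccc4)cc3O[C@@H]2c2ccc(O)cc2)cc1 | intermediate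
9 | (2S,3R,2''S,3''R)-5,7,5'',7''-tetrakis(benzyloxy)-4'''-hydroxy-4'-methoxy-3,3''-biflavanone | COc1ccc([C@H]2Oc3cc(OCc4ccccc4)cc(OCc4ccccc4)c3C(=O)[C@@H]2[C@H]2C(=O)c3c(OCc4ccccc4)cc(OCc4ccccc4)cc3O[C@@H]2c2ccc(O)cc2)cc1 | intermediate
10 | (2S,3R,2''S,3''R)-5,7,5'',7'',4'''-pentahydroxy-4'-methoxy-3,3''-biflavanone | COc1ccc([C@H]2Oc3cc(O)cc(O)c3C(=O)[C@@H]2[C@H]2C(=O)c3c(O)cc(O)cc3O[C@@H]2c2ccc(O)cc2)cc1 | target

## Step count and risk

Total step count: 7. Longest linear sequence: 7 steps (1 to 10; aldehyde 3 is bought).

**Step 3 (key step, proposed new method).**
- What may go wrong: poor facial selectivity or low conversion.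
  - The 6'-benzyloxy group offers the scandium a second, unproductive binding site on the other side of the carbonyl.
  - Product 5 is itself a chelating ligand and may hold back the catalyst.
  - The sensitised chalcone can lose its energy by E/Z isomerisation.
  - The Lewis acid may cyclise 4 to a flavanone.
- Fallback, from 4 back to 5: give up catalyst control of the absolute configuration. Compound 4 is irradiated with Sc(OTf)3 without a chiral ligand and Ru(bpy)3(PF6)2, or with a simple triplet sensitiser. This is the known, non-asymmetric head-to-head photodimerisation of chalcones. It should give 5 together with its mirror image, the (1R,2R,3S,4S)-cyclobutane F1. The two are separated by preparative chromatography on a chiral stationary phase, and 5 re-enters the route at step 4.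

**Step 5 (proposed new method).**
- What may go wrong:
  - After the first bond scission the intermediate may fragment at C3–C3'' as well (oxidative cycloreversion to two chalcone units) before the second electron is removed.
  - The quinone methide may tautomerise by loss of the C3 proton, which erases C3.
  - The ring B phenols of the product may be oxidised further.
- Fallback, from 4 to 8, with known chemistry and without the temporary bond:
  - Compound 4 is cyclised with NaOAc in refluxing EtOH to racemic 5,7-bis(benzyloxy)-2-[4-(methoxymethoxy)phenyl]chroman-4-one F2.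
  - F2 is deprotonated with LiHMDS in THF at −78 °C and the lithium enolate is oxidised with CuCl2 (oxidative homocoupling of ketone enolates). This should join two units at C3, anti to the C2 aryl groups, and give (2S,3R,2''S,3''R)-5,7,5'',7''-tetrakis(benzyloxy)-4',4'''-bis(methoxymethoxy)-3,3''-biflavanone F3 together with its enantiomer F4 and the meso (2S,3R,2''R,3''S) isomer F5.
  - F5 is removed on silica and F3 is separated from F4 on a chiral phase.
  - The two MOM ethers of F3 are cleaved with HCl in MeOH–THF to reach 8.

**Step 6.**
- What may go wrong: the methylation is statistical. Over-methylation to the di-ether and unreacted 8 limit the amount of 9 per pass, and the three closely related compounds must be separated. Any phenoxide formed on the way can open the flavanone ring.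
- Fallback, from 2 and 4 to 9, which removes the methylation from the biflavanone stage:
  - Compound 2 is condensed with 4-methoxybenzaldehyde (KOH, EtOH) to (E)-1-[2,4-bis(benzyloxy)-6-hydroxyphenyl]-3-(4-methoxyphenyl)prop-2-en-1-one F6.
  - The 2'-hydroxyl of 4 is capped (MOMCl, NaH, DMF) to give (E)-1-[2,4-bis(benzyloxy)-6-(methoxymethoxy)phenyl]-3-[4-(methoxymethoxy)phenyl]prop-2-en-1-one F7. F7 cannot chelate the scandium catalyst and is therefore not sensitised.
  - F6 is irradiated with an excess of F7 under the conditions of step 3, so that only scandium-bound F6 is excited and adds to F7. This should give the mixed head-to-head cyclobutane {(1S,2S,3R,4R)-2-[2,4-bis(benzyloxy)-6-(methoxymethoxy)benzoyl]-4-(4-methoxyphenyl)-3-[4-(methoxymethoxy)phenyl]cyclobutyl}[2,4-bis(benzyloxy)-6-hydroxyphenyl]methanone F8.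
  - Both MOM groups are cleaved (HCl, MeOH–THF) to {(1S,2S,3R,4R)-2-[2,4-bis(benzyloxy)-6-hydroxybenzoyl]-3-(4-hydroxyphenyl)-4-(4-methoxyphenyl)cyclobutyl}[2,4-bis(benzyloxy)-6-hydroxyphenyl]methanone F9.
  - F9 is electrolysed as in step 5 and should give 9 directly. Oxidation starts at the single free ring B phenol; scission gives a quinone methide and a 4-methoxybenzyl radical; a second electron transfer gives the 4-methoxybenzyl cation; both electrophilic carbons are captured by the ring A phenols.

**Step 7.**
- What may go wrong: over-reduction, that is hydrogenolysis of the benzylic C2–O1 and C2''–O1'' bonds to dihydrochalcone units, or incomplete removal of the hindered benzyl ethers at C5 and C5''.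
- Fallback, from 9 to 10: replace the reductive cleavage by a Lewis-acid dealkylation, BCl3 with pentamethylbenzene as cation scavenger in CH2Cl2 at −78 °C. No reducing agent is present, and the aryl methyl ether, which is not chelated to a carbonyl group, should survive at this temperature. No new compound is made (F0).

## Further compounds

F1 | step 3 | [(1R,2R,3S,4S)-3,4-bis[4-(methoxymethoxy)phenyl]cyclobutane-1,2-diyl]bis{[2,4-bis(benzyloxy)-6-hydroxyphenyl]methanone} (enantiomer of 5) | O=C(c1c(O)cc(OCc2ccccc2)cc1OCc1ccccc1)[C@@H]1[C@@H](c2ccc(OCOC)cc2)[C@H](c2ccc(OCOC)cc2)[C@H]1C(=O)c1c(O)cc(OCc2ccccc2)cc1OCc1ccccc1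
F2 | step 5 | racemic 5,7-bis(benzyloxy)-2-[4-(methoxymethoxy)phenyl]chroman-4-one | COCOc1ccc(C2CC(=O)c3c(OCc4ccccc4)cc(OCc4ccccc4)cc3O2)cc1
F3 | step 5 | (2S,3R,2''S,3''R)-5,7,5'',7''-tetrakis(benzyloxy)-4',4'''-bis(methoxymethoxy)-3,3''-biflavanone | COCOc1ccc([C@H]2Oc3cc(OCc4ccccc4)cc(OCc4ccccc4)c3C(=O)[C@@H]2[C@H]2C(=O)c3c(OCc4ccccc4)cc(OCc4ccccc4)cc3O[C@@H]2c2ccc(OCOC)cc2)cc1
F4 | step 5 | (2R,3S,2''R,3''S)-5,7,5'',7''-tetrakis(benzyloxy)-4',4'''-bis(methoxymethoxy)-3,3''-biflavanone | COCOc1ccc([C@@H]2Oc3cc(OCc4ccccc4)cc(OCc4ccccc4)c3C(=O)[C@H]2[C@@H]2C(=O)c3c(OCc4ccccc4)cc(OCc4ccccc4)cc3O[C@H]2c2ccc(OCOC)cc2)cc1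
F5 | step 5 | meso (2S,3R,2''R,3''S)-5,7,5'',7''-tetrakis(benzyloxy)-4',4'''-bis(methoxymethoxy)-3,3''-biflavanone | COCOc1ccc([C@H]2Oc3cc(OCc4ccccc4)cc(OCc4ccccc4)c3C(=O)[C@@H]2[C@@H]2C(=O)c3c(OCc4ccccc4)cc(OCc4ccccc4)cc3O[C@H]2c2ccc(OCOC)cc2)cc1
F6 | step 6 | (E)-1-[2,4-bis(benzyloxy)-6-hydroxyphenyl]-3-(4-methoxyphenyl)prop-2-en-1-one | COc1ccc(/C=C/C(=O)c2c(O)cc(OCc3ccccc3)cc2OCc2ccccc2)cc1
F7 | step 6 | (E)-1-[2,4-bis(benzyloxy)-6-(methoxymethoxy)phenyl]-3-[4-(methoxymethoxy)phenyl]prop-2-en-1-one | COCOc1ccc(/C=C/C(=O)c2c(OCOC)cc(OCc3ccccc3)cc2OCc2ccccc2)cc1
F8 | step 6 | {(1S,2S,3R,4R)-2-[2,4-bis(benzyloxy)-6-(methoxymethoxy)benzoyl]-4-(4-methoxyphenyl)-3-[4-(methoxymethoxy)phenyl]cyclobutyl}[2,4-bis(benzyloxy)-6-hydroxyphenyl]methanone | O=C(c1c(O)cc(OCc2ccccc2)cc1OCc1ccccc1)[C@H]1[C@H](c2ccc(OC)cc2)[C@@H](c2ccc(OCOC)cc2)[C@@H]1C(=O)c1c(OCOC)cc(OCc2ccccc2)cc1OCc1ccccc1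
F9 | step 6 | {(1S,2S,3R,4R)-2-[2,4-bis(benzyloxy)-6-hydroxybenzoyl]-3-(4-hydroxyphenyl)-4-(4-methoxyphenyl)cyclobutyl}[2,4-bis(benzyloxy)-6-hydroxyphenyl]methanone | O=C(c1c(O)cc(OCc2ccccc2)cc1OCc1ccccc1)[C@H]1[C@H](c2ccc(OC)cc2)[C@@H](c2ccc(O)cc2)[C@@H]1C(=O)c1c(O)cc(OCc2ccccc2)cc1OCc1ccccc1
F0 | step 7 | none | none
A1 | alternative 1 | (2S,3R,2''S,3''R)-4',4'''-di-O-acetyl-5,7,5'',7''-tetra-O-benzyl-3,3''-biflavanone | CC(=O)Oc1ccc([C@H]2Oc3cc(OCc4ccccc4)cc(OCc4ccccc4)c3C(=O)[C@@H]2[C@H]2C(=O)c3c(OCc4ccccc4)cc(OCc4ccccc4)cc3O[C@@H]2c2ccc(OC(C)=O)cc2)cc1
A2 | alternative 1 | 2,3-bis{(4-acetoxyphenyl)[3,5-bis(benzyloxy)phenoxy]methyl}succinic acid, configured as A1 at all four carbons | CC(=O)Oc1ccc([C@@H](Oc2cc(OCc3ccccc3)cc(OCc3ccccc3)c2)[C@H](C(=O)O)[C@@H](C(=O)O)[C@H](Oc2cc(OCc3ccccc3)cc(OCc3ccccc3)c2)c2ccc(OC(C)=O)cc2)cc1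
A3 | alternative 2 | tetracyclic 1,2-diarylcyclobutene with both pyran rings closed | COc1ccc(cc1)[C@H]1Oc2cc(OCc3ccccc3)cc(OCc3ccccc3)c2C2=C3c4c(OCc5ccccc5)cc(OCc5ccccc5)cc4O[C@H](c4ccc(OCc5ccccc5)cc4)[C@H]3[C@H]12
A4 | alternative 2 | twelve-membered macrocycle with a diaryl alkyne (C4≡C4'') and an E alkene (C3=C3''), configured as A3 at C2 and C2'' | COc1ccc(cc1)[C@@H]1/C=C/[C@@H](c2ccc(OCc3ccccc3)cc2)Oc2cc(OCc3ccccc3)cc(OCc3ccccc3)c2C#Cc2c(OCc3ccccc3)cc(OCc3ccccc3)cc2O1
A5 | alternative 3 | (2S,3R,2''S,3''R)-4'''-O-benzyl-5,7,5'',7''-tetra-O-benzyl-4'-O-methyl-3,3''-biflavanone | COc1ccc([C@H]2Oc3cc(OCc4ccccc4)cc(OCc4ccccc4)c3C(=O)[C@@H]2[C@H]2C(=O)c3c(OCc4ccccc4)cc(OCc4ccccc4)cc3O[C@@H]2c2ccc(OCc3ccccc3)cc2)cc1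
A6 | alternative 3 | 5,5',7,7'-tetrakis(benzyloxy)-3,3'-bichromone | O=c1c(-c2coc3cc(OCc4ccccc4)cc(OCc4ccccc4)c3c2=O)coc2cc(OCc3ccccc3)cc(OCc3ccccc3)c12
A7 | alternative 3 | 4-methoxyphenylboronic acid | COc1ccc(B(O)O)cc1
A8 | alternative 3 | 4-(benzyloxy)phenylboronic acid | OB(O)c1ccc(OCc2ccccc2)cc1
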